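Slowness is what to watch at the start: in maple, with the charges held, the first step alone gives D a half-life of 110 s, longer than the run.

    D + J → G + Z (k1 = 0.30 M⁻¹ s⁻¹)
    D + G → Z + G, rate k2*[G]*[D] (k2 = 3.1 M⁻¹ s⁻¹)
    Z → E (k3 = 0.025 s⁻¹)

| flask | D | J | remark | time |
|---|---|---|---|---|
| ash | 0.22 M | 10 mol% | a single well-mixed tank run continuously and read at steady state, 15 s in it on average |  |
| maple | 0.22 M | 10 mol% | a closed flask charged with all of it at once and left for 15 s | 15 s |
| oak | 0.22 M (fed, over 12.0 s) | 10 mol% | a stirred flask in which D is dosed at a steady rate over 12.0 s without added volume, worked up at 15 s | 15 s |
- order of the set-ups by the amount of Z at the outlet or at the end, in percent of the D put in, highest first (ash / maple / oak)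
- amount of Z at the outlet or at the end, in percent of the D put in, ash
- amount of Z at the outlet or at the end, in percent of the D put in, maple
- amount of Z at the outlet or at the end, in percent of the D put in, oak
- the stated concentrations are those of everything mixed, before any reaction; amounts are the same in each set-up
- the feed brings no volume worth counting
- run time (maple): 15 s

In the first instants there is no G, and G comes from J by the first step. D is then used by the second step at s·[G]/[J] times the rate of the first, where s = k_G/k_J = 10.3, a selectivity factor with k_G and k_J the constants of those steps. In maple this ratio passes unity near 1.47 s, and the second step leads from then on.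

[D] cancels from that ratio, so the middle of the run can be reckoned. Let x = k_J∫[D]dt, let n be the loading and let b be the share of J gone, so that J falls as e^(−x). In maple and oak the share of D used is then u = n[b + s(x − b)].

For maple we try 33.3% used, so D averages 0.833 of its charge, x = 0.825, and u returns 32.8%. Toward the end of maple Z decays, and with a mean age that we take as 5.00 s we keep 28.7%.

For oak, D counts as full charge for 9.00 s. A trial of 16.7% used in oak gives x = 0.545 and returns 17.1%, and a mean age that we take as 3.75 s leaves 15.5%.

In the ash tank, with τ the mean stay of 15 s, a = k_J[D]τ and b = a/(1+a), u = n·b·(1+s·a). A trial of 33.3% used in ash gives a = 0.660 and returns 31.1%, and dividing by 1+k₃τ, with k₃ the constant of the third step, leaves 22.6%.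

The forecast gives maple > ash > oak, with 23.3% for ash, 29.6% for maple and 15.6% for oak, holding that "the closed flask, with full D from the start, makes the most Z". The simulation gives maple > ash > oak, with 23.3% for ash, 29.2% for maple and 15.6% for oak.

In oak at 12.0 s the second step uses D 4.7 times as fast as the first, and s·[G]/[J] from the amounts then standing gives 4.72. At that moment in oak Z's half-life of 28 s is shorter than D's 32 s by the second step. For the neighbour, oak at 0.37 M of D with the loading and the time held, a trial of 33.3% used gives x = 0.833, u = 33.3% and Z 30.2%. The simulation gives 30.5% of Z with 66% of D left.

All constants were drawn at random within sensible limits, and the outcome is calculated.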